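**Strategy.** Everything rests on disconnecting C5–C6 of ring B. Ring B (C4a, C5, C6, C7, C8, C8a), with the C8a methyl, an oxygen-derived C5 and the C6 2-hydroxypropan-2-yl group, is a masked p-menthane-3,8-diol. An acid-promoted aldehyde–alkene (Prins) cyclisation with water capture therefore closes ring B, forms C5–C6 and sets C6 together with the tertiary carbinol in one operation. Its precursor is a ring A aldehyde: C4a carries CHO and bromine, C8a the methyl and a 4-methylpent-3-enyl chain, C1 the arylated side chain. The arene is carried as its 3,5-dibromo-2,4,6-trimethoxy form, which blocks it against electrophiles and stores the two formyl groups.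

Key step: step 10

Remark (labels): Cα is the benzylic carbon; ring A = C1, C2, C3, C4, C4a, C8a; ring B = C4a, C5, C6, C7, C8, C8a; β is the face of the 8a-methyl group, α the opposite face; Ar = 2,4,6-trimethoxyphenyl, ArBr2 = 3,5-dibromo-2,4,6-trimethoxyphenyl; homoprenyl = 4-methylpent-3-enyl.

Remark (assumption): the C5 carbinol of 17 is drawn as the equatorial (α) epimer expected from the chair transition state; either epimer would serve, because C5 becomes sp2 in step 11.

Step 1
Reactants: 1 1,3,5-trimethoxybenzene; 2 (E)-5-methylhex-2-enal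
Product: 3 (3S)-5-methyl-3-(2,4,6-trimethoxyphenyl)hexanal
Conditions: (2R,5R)-5-benzyl-2-tert-butyl-3-methylimidazolidin-4-one·CF3CO2H (20 mol%), 1 (2 equiv), CHCl3, −20 → 0 °C
Reagents that add atoms: none
Why: Iminium-catalysed Friedel–Crafts conjugate addition, in which the arene (in excess to suppress double alkylation) should attack the β-carbon of the (E)-iminium ion on the face left open by the benzyl and tert-butyl groups of the (2R,5R)-catalyst, setting Cα as S.

Step 2
Reactants: 3 (3S)-5-methyl-3-(2,4,6-trimethoxyphenyl)hexanal; 4 (E)-1-bromoprop-1-ene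
Product: 6 (2E,6S)-8-methyl-6-(2,4,6-trimethoxyphenyl)non-2-en-4-ol (both C4 epimers), via (E)-prop-1-enyllithium 5 (not isolated)
Conditions: 4, t-BuLi (2 equiv), Et2O, −78 °C; then 3, −78 °C; H2O
Reagents that add atoms: none
Why: Stereoretentive bromine–lithium exchange followed by 1,2-addition of the (E)-alkenyllithium to the aldehyde should give the allylic alcohol; the new carbinol centre is uncontrolled and is erased in step 3.

Step 3
Reactants: 6 (2E,6S)-8-methyl-6-(2,4,6-trimethoxyphenyl)non-2-en-4-ol
Product: 7 (2E,6S)-8-methyl-6-(2,4,6-trimethoxyphenyl)non-2-en-4-one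
Conditions: DMP, CH2Cl2, 0 → 23 °C
Reagents that add atoms: none
Why: Dess–Martin oxidation of a secondary allylic alcohol proceeds under near-neutral conditions that should spare the electron-rich arene and the (E)-alkene, and both carbinol epimers converge on one enone.

Step 4
Reactants: 7 (2E,6S)-8-methyl-6-(2,4,6-trimethoxyphenyl)non-2-en-4-one
Product: 8 tert-butyl(dimethyl){[(2E,4Z,6S)-8-methyl-6-(2,4,6-trimethoxyphenyl)nona-2,4-dien-4-yl]oxy}silane
Conditions: TBSOTf, Et3N, CH2Cl2, −78 → 0 °C
Reagents that add atoms: tert-butyldimethylsilyl trifluoromethanesulfonate, CC(C)(C)[Si](C)(C)OS(=O)(=O)C(F)(F)F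
Why: Soft enolisation (silyl triflate and amine) toward the α′-methylene should give the cross-conjugated 2-silyloxy diene, with the (Z)-enol ether favoured because the branched Cα group then lies cis to oxygen and not to the vinyl group.

Step 5
Reactants: 8 (2E,4Z,6S)-2-silyloxy diene; 9 geranial [(2E)-3,7-dimethylocta-2,6-dienal]
Product: 10 ring A cycloadduct: C4a carbaldehyde with the C2=C3 enol ether (C2–OTBS); the C1 (1S)-3-methyl-1-Ar-butyl group and 4-Me and 4a-CHO and 8a-Me all β; 8a-homoprenyl α
Conditions: Me2AlCl (20 mol%), CH2Cl2, −78 → −20 °C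
Reagents that add atoms: none
Why: Lewis-acid-promoted Diels–Alder reaction in which the enol ether terminus C1 bonds to the enal β-carbon (C8a) under 2-silyloxy-diene regiocontrol, the endo (CHO) transition state of the (E,Z)-diene with (E)-geranial places the C1 side chain, 4-Me, 4a-CHO and 8a-Me on one face, and allylic 1,3-strain holds the Cα–H in the diene plane so that the dienophile should approach anti to the aryl group, relaying Cα (S) to C1, C4 and C8a.

Step 6
Reactants: 10 ring A cycloadduct (C2–OTBS enol ether)
Product: 11 ring A enol triflate (C2–OSO2CF3 on C2=C3; other groups and configurations as in 10)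
Conditions: CsF, PhNTf2, DME, 23 °C
Reagents that add atoms: N-phenylbis(trifluoromethanesulfonimide), O=S(=O)(N(c1ccccc1)S(=O)(=O)C(F)(F)F)C(F)(F)F
Why: Fluoride-induced cleavage of the silyl enol ether gives the regiodefined caesium enolate, which is O-triflated in situ (enolate triflation) fast enough that equilibration toward C1 should not occur, while the hindered aldehyde is inert to these non-nucleophilic reagents.

Step 7
Reactants: 11 ring A enol triflate
Product: 12 ring A cyclohexene aldehyde (plain C2=C3 alkene; other groups and configurations as in 10)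
Conditions: Pd(OAc)2 (5 mol%), PPh3 (12 mol%), HCO2H, n-Bu3N, DMF, 60 °C
Reagents that add atoms: none
Why: Palladium-catalysed formate reduction of an enol triflate (oxidative addition, formate exchange, decarboxylation, reductive elimination) should replace the C2 oxygen by hydrogen without touching the aldehyde or either alkene.

Step 8
Reactants: 12 ring A cyclohexene aldehyde
Product: 13 saturated ring A aldehyde (C1 side chain and 4-Me and 4a-CHO and 8a-Me β; 8a-homoprenyl α)
Conditions: KO2CN=NCO2K, AcOH, CH2Cl2/i-PrOH, 23 °C
Reagents that add atoms: none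
Why: Diimide reduction transfers hydrogen in a concerted syn fashion fastest to the cis-disubstituted ring alkene, so the trisubstituted side-chain alkene and the aldehyde should survive and no stereocentre is touched.

Step 9
Reactants: 13 saturated ring A aldehyde
Product: 16 ring A 4aα-bromo aldehyde bearing the ArBr2 side chain (key-step precursor), via potassium enolate 14 (not isolated), via 4aα-bromo aldehyde 15 (not isolated)
Conditions: KH, THF, 0 → 23 °C; NBS (1.05 equiv), −78 °C; then NBS (2.1 equiv), MeCN, −40 → 0 °C; H2O
Reagents that add atoms: N-bromosuccinimide, O=C1CCC(=O)N1Br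
Why: Enolate α-bromination followed by electrophilic aromatic bromination: NBS should attack the exocyclic enolate on the α face, anti to the syn-axial C4 and C8a methyl groups, placing bromine trans to the 8a-methyl, and the further NBS should brominate the two free positions of the trimethoxyarene much faster than the trisubstituted alkene.

Step 10
Reactants: 16 ring A 4aα-bromo aldehyde with ArBr2 side chain
Product: 17 trans-fused bromohydrin diol (4aα-Br, 5α-OH, 6β-(2-hydroxypropan-2-yl), 8aβ-Me, ArBr2 side chain)
Conditions: H2SO4 (5% aq.)/THF (1:2), 40 °C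
Reagents that add atoms: water, O
Why: Protonation of the α-bromo aldehyde makes C5 electrophilic, the trisubstituted alkene attacks it through C6 and water captures the resulting tertiary 2-propyl cation, so C5–C6 and the tertiary carbinol arise in one operation; the closest known reaction is the aqueous-acid Prins cyclisation of citronellal-type aldehydes to p-menthane-3,8-diols. Ring B closes through a six-membered chair in which both reacting π bonds are exocyclic to the new ring (6-exo with respect to the alkene). Because the 4a-CHO (β) and the 8a-homoprenyl chain (α) are trans and both equatorial on the ring A chair, the new ring can only be trans-fused. C6 is set β (cis to the 8a-methyl) because the cationic carbon takes the equatorial site, the axial one being syn-axial to the 4aα-bromine, and the C5 hydroxyl should be equatorial (α) to avoid the axial 8a-methyl, although its configuration no longer matters after step 11. The step needs the aldehyde to be activated in preference to simple hydration of the alkene, and water to outcompete proton loss and arene attack: the inductively activated α-bromo aldehyde, the large excess of water and the fully substituted dibromoarene should secure this.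

Step 11
Reactants: 17 trans-fused bromohydrin diol
Product: 18 C4a=C5 alkene tertiary alcohol (target skeleton with ArBr2 side chain)
Conditions: Zn dust, AcOH/THF, 40 °C
Reagents that add atoms: none
Why: Zinc-mediated reductive elimination of a bromohydrin (Boord-type) starts at the tertiary C4a–Br bond and expels the acid-activated C5 oxygen, so the alkene can only form between C4a and C5; the reduced ring-fusion centre is configurationally free, so the gauche Br/OH arrangement should not block elimination, and aryl bromides and the tertiary alcohol are inert.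

Step 12
Reactants: 18 C4a=C5 alkene tertiary alcohol with ArBr2 side chain
Product: 20 3′,5′-diformyl-2′,4′,6′-trimethoxyphenyl compound (target tri-O-methyl ether), via trilithiated intermediate 19 (not isolated)
Conditions: t-BuLi (5.2 equiv), THF, −78 °C; DMF, −78 → 0 °C; H2O
Reagents that add atoms: N,N-dimethylformamide, CN(C)C=O
Why: After deprotonation of the tertiary alcohol, double bromine–lithium exchange gives a dilithioarene whose carbanions are each flanked by two methoxy groups, and DMF formylates both (Bouveault-type formylation), the tetrahedral adducts collapsing to the dialdehyde only on aqueous work-up.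

Step 13
Reactants: 20 target tri-O-methyl ether
Product: 21 target, CNP0108656.4
Conditions: NaSEt (10 equiv), DMF, 120 °C; then aq. HCl
Reagents that add atoms: none
Why: Nucleophilic O-demethylation (SN2 attack of thiolate at methyl) is eased because every methoxy group is ortho or para to a formyl group, and the basic, non-Lewis-acidic conditions should spare the tertiary homoallylic alcohol and the C4a=C5 alkene.

**Compound list**

1 | 1,3,5-trimethoxybenzene | COc1cc(OC)cc(OC)c1 | starting material
2 | (E)-5-methylhex-2-enal | CC(C)C/C=C/C=O | starting material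
3 | (3S)-5-methyl-3-(2,4,6-trimethoxyphenyl)hexanal | CC(C)C[C@H](c1c(OC)cc(OC)cc1OC)CC=O | intermediate
4 | (E)-1-bromoprop-1-ene | C/C=C/Br | starting material
5 | (E)-prop-1-enyllithium | C/C=C/[Li] | intermediate
6 | (2E,6S)-8-methyl-6-(2,4,6-trimethoxyphenyl)non-2-en-4-ol, both C4 epimers | CC(C)C[C@H](c1c(OC)cc(OC)cc1OC)CC(O)/C=C/C | intermediate
7 | (2E,6S)-8-methyl-6-(2,4,6-trimethoxyphenyl)non-2-en-4-one | CC(C)C[C@H](c1c(OC)cc(OC)cc1OC)CC(=O)/C=C/C | intermediate
8 | tert-butyl(dimethyl){[(2E,4Z,6S)-8-methyl-6-(2,4,6-trimethoxyphenyl)nona-2,4-dien-4-yl]oxy}silane | CC(C)C[C@H](c1c(OC)cc(OC)cc1OC)/C=C(\O[Si](C)(C)C(C)(C)C)/C=C/C | intermediate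
9 | geranial, (2E)-3,7-dimethylocta-2,6-dienal | CC(C)=CCC/C(C)=C/C=O | starting material
10 | ring A cycloadduct: cyclohexene with C2=C3 as C2–OTBS enol ether; C1 (1S)-3-methyl-1-Ar-butyl, 4-Me, 4a-CHO, 8a-Me all β; 8a-homoprenyl α | CC(C)C[C@H](c1c(OC)cc(OC)cc1OC)[C@H]1C(O[Si](C)(C)C(C)(C)C)=C[C@@H](C)[C@@H](C=O)[C@]1(C)CCC=C(C)C | intermediate
11 | ring A enol triflate: as 10 with C2–OSO2CF3 | CC(C)C[C@H](c1c(OC)cc(OC)cc1OC)[C@H]1C(OS(=O)(=O)C(F)(F)F)=C[C@@H](C)[C@@H](C=O)[C@]1(C)CCC=C(C)C | intermediate
12 | ring A cyclohexene aldehyde: as 10 with unsubstituted C2=C3 | CC(C)C[C@H](c1c(OC)cc(OC)cc1OC)[C@H]1C=C[C@@H](C)[C@@H](C=O)[C@]1(C)CCC=C(C)C | intermediate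
13 | saturated ring A aldehyde: C1 side chain, 4-Me, 4a-CHO, 8a-Me β; 8a-homoprenyl α | CC(C)C[C@H](c1c(OC)cc(OC)cc1OC)[C@H]1CC[C@@H](C)[C@@H](C=O)[C@]1(C)CCC=C(C)C | intermediate
14 | potassium enolate of 13 (C4a=C5–OK) | CC(C)C[C@H](c1c(OC)cc(OC)cc1OC)[C@H]1CC[C@@H](C)C(=C[O-])[C@]1(C)CCC=C(C)C.[K+] | intermediate
15 | ring A 4aα-bromo-4aβ-carbaldehyde with Ar side chain | CC(C)C[C@H](c1c(OC)cc(OC)cc1OC)[C@H]1CC[C@@H](C)[C@@](Br)(C=O)[C@]1(C)CCC=C(C)C | intermediate
16 | ring A 4aα-bromo-4aβ-carbaldehyde with ArBr2 side chain (key-step precursor) | CC(C)C[C@H](c1c(OC)c(Br)c(OC)c(Br)c1OC)[C@H]1CC[C@@H](C)[C@@](Br)(C=O)[C@]1(C)CCC=C(C)C | intermediate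
17 | trans-fused bromohydrin diol: 4aα-Br, 5α-OH, 6β-(2-hydroxypropan-2-yl), 8aβ-Me, 4β-Me, 1β-side chain with ArBr2 (key-step product) | CC(C)C[C@H](c1c(OC)c(Br)c(OC)c(Br)c1OC)[C@H]1CC[C@@H](C)[C@@]2(Br)[C@H](O)[C@@H](C(C)(C)O)CC[C@@]21C | intermediate
18 | C4a=C5 alkene tertiary alcohol with ArBr2 side chain | CC(C)C[C@H](c1c(OC)c(Br)c(OC)c(Br)c1OC)[C@H]1CC[C@@H](C)C2=C[C@@H](C(C)(C)O)CC[C@@]21C | intermediate
19 | lithium alkoxide of 18 with both aryl bromines exchanged for lithium | CC(C)C[C@H](c1c(OC)c([Li])c(OC)c([Li])c1OC)[C@H]1CC[C@@H](C)C2=C[C@@H](C(C)(C)O[Li])CC[C@@]21C | intermediate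
20 | target tri-O-methyl ether (3′,5′-diformyl-2′,4′,6′-trimethoxyphenyl) | CC(C)C[C@H](c1c(OC)c(C=O)c(OC)c(C=O)c1OC)[C@H]1CC[C@@H](C)C2=C[C@@H](C(C)(C)O)CC[C@@]21C | intermediate
21 | CNP0108656.4, (αS,1R,4R,6S,8aR) | CC(C)C[C@H](c1c(O)c(C=O)c(O)c(C=O)c1O)[C@H]1CC[C@@H](C)C2=C[C@@H](C(C)(C)O)CC[C@@]21C | target

**Step count and risk**

Total step count: 13. Longest linear sequence: 13 steps (1 and 2 to 21).

Steps most likely to fail:

Step 5. The cycloaddition may be too slow at the fully substituted β-carbon of the enal, the silyl enol ether may add to the aldehyde carbonyl instead, and facial discrimination by Cα may be weak. The fallback sets out from 8 and comes back at 10. Diene 8 would be heated with but-2-ynal (toluene, 80 °C), a linear and unhindered dienophile without an endo/exo question, to give the cyclohexa-1,4-diene carbaldehyde F1, in which C1 and C4 are cis and the C4a=C8a enal carries the 8a-methyl. Copper-catalysed conjugate addition of (4-methylpent-3-enyl)magnesium bromide F2 (from 5-bromo-2-methylpent-2-ene and Mg; CuBr·SMe2, THF, −78 °C) anti to the C1 side chain would then create the quaternary C8a, and protonation on work-up would return 10. The C4a epimer ratio is irrelevant because C4a is enolised in step 9.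

Step 9. During the second stage NBS may attack the side-chain alkene (bromonium formation or allylic bromination) in competition with the arene, and the one-pot sequence may give mixtures of partly brominated material. The fallback sets out from 13 and comes back at 17. Only the enolate bromination would be run (KH, then 1.05 equiv NBS) and 15 isolated. Compound 15 would be cyclised with aqueous H2SO4/THF as in step 10 to the bromohydrin diol F3, and the arene of F3, now in a molecule without any alkene, would be dibrominated with NBS (2.1 equiv, MeCN, 0 °C) to reach 17.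

Step 10. Proton loss from the tertiary cation, slow closure through the chair that carries two syn-axial methyl groups, or acid-induced ionisation of the bromohydrin may divert material. The fallback sets out from 16 and comes back at 17. A Me2AlCl-promoted intramolecular carbonyl-ene reaction (CH2Cl2, −78 °C) through the same chair would form C5–C6 and give the 6β-isopropenyl bromohydrin F4. A Mukaiyama hydration of its 1,1-disubstituted alkene (Co(acac)2 cat., PhSiH3, O2, i-PrOH) would then install the tertiary alcohol of 17.

**Further compounds**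

F1 | step 5 | 4-(tert-butyldimethylsilyloxy)-2,6-dimethyl-3-[(1S)-3-methyl-1-(2,4,6-trimethoxyphenyl)butyl]cyclohexa-1,4-diene-1-carbaldehyde, 3,6-cis | CC(C)C[C@H](c1c(OC)cc(OC)cc1OC)[C@H]1C(O[Si](C)(C)C(C)(C)C)=C[C@@H](C)C(C=O)=C1C
F2 | step 5 | (4-methylpent-3-enyl)magnesium bromide | CC(C)=CCC[Mg]Br
F3 | step 9 | trans-fused bromohydrin diol with unbrominated Ar side chain (4aα-Br, 5α-OH, 6β-(2-hydroxypropan-2-yl)) | CC(C)C[C@H](c1c(OC)cc(OC)cc1OC)[C@H]1CC[C@@H](C)[C@@]2(Br)[C@H](O)[C@@H](C(C)(C)O)CC[C@@]21C
F4 | step 10 | trans-fused 6β-isopropenyl bromohydrin with ArBr2 side chain (4aα-Br, 5α-OH) | CC(C)C[C@H](c1c(OC)c(Br)c(OC)c(Br)c1OC)[C@H]1CC[C@@H](C)[C@@]2(Br)[C@H](O)[C@@H](C(C)=C)CC[C@@]21C
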